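Everything rests on disconnecting the C2–C3 bond of pyran ring C in the third flavan unit (unit C, bonded through C4 to C8 of the terminal unit D). C2 carries the ring oxygen O1 and C3 the hydroxyl, so this bond is the retron of a cyclic enol ether. In one operation a titanium methylidene converts an open-chain aryl 3,4-bis(benzyloxy)benzoate, whose ortho substituent is a 1-arylallyl group, into the flav-2-ene: the ester carbonyl carbon becomes C2, the vinyl CH becomes C3. The preset diarylmethine C4 then steers hydroboration to install C3 and C2; two 4α-selective cation couplings with catechin-derived electrophiles add units B and A.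

Key step: step 9

Remarks on the chemistry:
- The flavan units are lettered A to D from the upper chain end to the terminal unit; flavan numbering (O1, C2, C3, C4, C4a, C5 to C8, C8a) is used within each unit.
- Assumption: 3,3′-dibromo-1,1′-bi-2-naphthol is used as the catalyst enantiomer that gives the (S)-diarylmethine in step 7; the sense of induction is assigned by a model run.
- Assumption: (+)-catechin, 3,5-bis(benzyloxy)phenol, dibutyl vinylboronate and 3,4-bis(benzyloxy)benzoic acid are taken as catalogue compounds.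
- Unit B is introduced with an electrophile that keeps C8 free for the next extension; unit A, the chain end, is introduced with the C8-brominated electrophile, whose bromine is removed in the final hydrogenation.

Step 1
Reactants: 1 (+)-catechin
Product: 2 5,7,3′,4′-tetra-O-benzyl-(+)-catechin
Conditions: BnBr (4.5 equiv), K2CO3, DMF, 0 °C → rt
Reagents that add atoms: benzyl bromide BrCc1ccccc1
Why: Williamson O-alkylation of the four phenoxides formed by K2CO3 should leave the less acidic secondary 3-OH and both stereocenters untouched.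

Step 2
Reactants: 2 5,7,3′,4′-tetra-O-benzyl-(+)-catechin
Product: 3 (2R,3S,4S)-5,7,3′,4′-tetra-O-benzyl-4-(2-ethoxyethoxy)flavan-3-ol
Conditions: DDQ (2 equiv), 2-ethoxyethanol (5 equiv), CH2Cl2, rt
Reagents that add atoms: 2-ethoxyethanol CCOCCO
Why: DDQ-mediated benzylic oxidation (hydride abstraction at C4, assisted by the 5,7-dialkoxy ring A) gives a quinone methide-type cation that the alcohol should capture anti to the C2 aryl group (4β), installing the leaving group for later C4 cation chemistry.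

Step 3
Reactants: 3 (2R,3S,4S)-5,7,3′,4′-tetra-O-benzyl-4-(2-ethoxyethoxy)flavan-3-ol
Product: 4 (2R,3S,4S)-3-O-acetyl-5,7,3′,4′-tetra-O-benzyl-4-(2-ethoxyethoxy)flavan
Conditions: Ac2O, pyridine, DMAP (cat.), rt
Reagents that add atoms: acetic anhydride CC(=O)OC(C)=O
Why: DMAP-catalysed acylation of the secondary alcohol should install the 3-acetoxy group that later participates at C4 and so enforces 3,4-trans coupling.

Step 4
Reactants: 2 5,7,3′,4′-tetra-O-benzyl-(+)-catechin
Product: 5 3,5,7,3′,4′-penta-O-benzyl-(+)-catechin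
Conditions: NaH, BnBr, DMF, 0 °C → rt
Reagents that add atoms: benzyl bromide BrCc1ccccc1
Why: Williamson etherification of the sodium alkoxide protects the 3-OH of unit D against the organolithium, acylation and titanium steps, and the group is removed only in the final hydrogenolysis.

Step 5
Reactants: 5 3,5,7,3′,4′-penta-O-benzyl-(+)-catechin
Product: 6 8-bromo-3,5,7,3′,4′-penta-O-benzyl-(+)-catechin
Conditions: NBS (1.0 equiv), CH2Cl2, −78 °C → rt
Reagents that add atoms: N-bromosuccinimide O=C1CCC(=O)N1Br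
Why: Electrophilic aromatic bromination should occur at C8, the most nucleophilic ring A position of 5,7-dialkoxyflavans, giving a regiodefined handle for metalation.

Step 6
Reactants: 6 8-bromo-3,5,7,3′,4′-penta-O-benzyl-(+)-catechin
Product: 8 3,5,7,3′,4′-penta-O-benzyl-(+)-catechin-8-carbaldehyde, via 8-lithio-penta-O-benzylcatechin 7 (not isolated)
Conditions: n-BuLi, THF, −78 °C; DMF, −78 → 0 °C; H2O
Reagents that add atoms: N,N-dimethylformamide CN(C)C=O
Why: Bromine–lithium exchange followed by formylation of the aryllithium with DMF (Bouveault aldehyde synthesis) places at C8 of unit D the carbon that becomes C4 of unit C.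

Step 7
Reactants: 8 3,5,7,3′,4′-penta-O-benzyl-(+)-catechin-8-carbaldehyde, 9 3,5-bis(benzyloxy)phenol, 10 dibutyl vinylboronate
Product: 12 3,5-bis(benzyloxy)-2-[(1S)-1-(penta-O-benzylcatechin-8-yl)prop-2-en-1-yl]phenol, via o-quinone methide 11 (not isolated)
Conditions: 9 (2 equiv), 10 (2 equiv), 3,3′-dibromo-1,1′-bi-2-naphthol (20 mol %, enantiomer as required for 12), 4 Å molecular sieves, PhCF3, 45 °C; aqueous work-up
Reagents that add atoms: none
Why: Boron-templated ortho-hydroxyalkylation of phenol 9 by aldehyde 8 and loss of borate give o-quinone methide 11, to whose methide carbon the vinyl group is transferred inside a chiral biphenol–boronate complex (Petasis-type three-component condensation), so the catalyst rather than the remote stereocenters of unit D should select the face and set the diarylmethine center as S.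

Step 8
Reactants: 12 3,5-bis(benzyloxy)-2-[(1S)-1-(penta-O-benzylcatechin-8-yl)prop-2-en-1-yl]phenol, 13 3,4-bis(benzyloxy)benzoic acid
Product: 14 3,5-bis(benzyloxy)-2-[(1S)-1-(penta-O-benzylcatechin-8-yl)prop-2-en-1-yl]phenyl 3,4-bis(benzyloxy)benzoate
Conditions: EDC·HCl, DMAP, CH2Cl2, rt
Reagents that add atoms: none
Why: Steglich esterification of the phenol (O1 of unit C) with the ring B acid puts the future C2 in place as the ester carbonyl carbon without touching the allylic diarylmethine center.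

Step 9
Reactants: 14 3,5-bis(benzyloxy)-2-[(1S)-1-(penta-O-benzylcatechin-8-yl)prop-2-en-1-yl]phenyl 3,4-bis(benzyloxy)benzoate
Product: 16 (4S)-5,7,3′,4′-tetra-O-benzyl-4-(penta-O-benzylcatechin-8-yl)flav-2-ene, via acyclic enol ether 15 (not isolated)
Conditions: Cp2Ti(μ-Cl)(μ-CH2)AlMe2 (Tebbe reagent, 4 equiv), THF, 0 → 25 °C, then 65 °C; 1 M NaOH work-up, basic alumina
Reagents that add atoms: none
Why: Cp2Ti=CH2 released from the reagent first methylenates the only carbonyl group, the aryl ester, to the 1-aryloxy-1-arylethene 15 (Wittig-like [2+2] and cycloreversion driven by the Ti=O bond); on heating, further methylidene engages the terminal vinyl group to a titanium alkylidene on C3, which closes onto the enol ether through a titanacyclobutane and expels ethylene, forming C2=C3. The closest known reaction type is the tandem ester methylenation/ring-closing enol ether–olefin metathesis of olefinic esters to cyclic enol ethers with titanium methylidenes. The ring closed is the six-membered pyran ring C of unit C, by ring-closing metathesis between two sp2 termini, the new double bond being endocyclic (a 4H-chromene). No stereocenter is created; C4 is not touched because no intermediate involves the C4–H bond, and this center then controls C3 and C2 in step 10. The step needs chemoselectivity (secured by there being one carbonyl and one alkene), six-membered closure over intermolecular metathesis (secured by the 1,6-relationship of the reacting carbons, the hindered diarylmethine beside the vinyl group and dilution), and no migration of the double bond into conjugation with the two aryl groups (secured by non-acidic conditions and a basic work-up).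

Step 10
Reactants: 16 (4S)-5,7,3′,4′-tetra-O-benzyl-4-(penta-O-benzylcatechin-8-yl)flav-2-ene
Product: 18 nona-O-benzyl catechin-(4α→8)-catechin (unit C 3-OH free; unit D 3-O-benzyl), via C3-alkylborane 17 (not isolated)
Conditions: BH3·THF (3 equiv), THF, 0 °C → rt; then aq. NaOH, H2O2, 0 °C
Reagents that add atoms: hydrogen peroxide OO
Why: Hydroboration–oxidation of the cyclic enol ether should place boron on C3 (β-carbon of the enol ether) and hydrogen on C2 in a syn fashion on the face opposite the pseudoaxial C4 aryl group (unit D, pushed axial by peri strain with the C5 benzyloxy group), so C4 sets C3 (S) and C2 (R) as 3,4-trans and 2,3-trans, and the C–B bond is oxidised with retention.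

Step 11
Reactants: 18 nona-O-benzyl catechin-(4α→8)-catechin (unit C 3-OH free; unit D 3-O-benzyl), 4 (2R,3S,4S)-3-O-acetyl-5,7,3′,4′-tetra-O-benzyl-4-(2-ethoxyethoxy)flavan
Product: 20 protected trimer B–C–D (3-O-acetyl on unit B; 3-OH on unit C; 3-O-benzyl on unit D), via acetoxonium triflate 19 (not isolated)
Conditions: TMSOTf (cat.), CH2Cl2, −78 °C, slow addition of 4 (1.0 equiv); Et3N quench
Reagents that add atoms: none
Why: TMSOTf ionises the C4 acetal of 4 to a flavan-4-yl cation bridged on the β face by the 3-acetoxy group (19), and Friedel–Crafts-type attack from the α face by C8 of unit C, the most nucleophilic free position of the dimer, should give the 4α (3,4-trans) interflavan bond, slow addition of 4 limiting its self-condensation.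

Step 12
Reactants: 4 (2R,3S,4S)-3-O-acetyl-5,7,3′,4′-tetra-O-benzyl-4-(2-ethoxyethoxy)flavan
Product: 21 (2R,3S,4S)-3-O-acetyl-5,7,3′,4′-tetra-O-benzyl-8-bromo-4-(2-ethoxyethoxy)flavan
Conditions: NBS (1.05 equiv), CH2Cl2, −78 → 0 °C
Reagents that add atoms: N-bromosuccinimide O=C1CCC(=O)N1Br
Why: Electrophilic aromatic bromination should again select C8 of the 5,7-dialkoxy ring A under cold, neutral conditions that spare the C4 acetal and the 3-acetate, and the bromine caps the one position through which this electrophile could act as its own nucleophile.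

Step 13
Reactants: 20 protected trimer B–C–D (3-O-acetyl on unit B; 3-OH on unit C; 3-O-benzyl on unit D), 21 (2R,3S,4S)-3-O-acetyl-5,7,3′,4′-tetra-O-benzyl-8-bromo-4-(2-ethoxyethoxy)flavan
Product: 23 protected 8-bromo tetramer A–B–C–D (8-bromo on unit A; 3-O-acetyl on units A and B; 3-OH on unit C; 3-O-benzyl on unit D), via 8-bromo acetoxonium triflate 22 (not isolated)
Conditions: TMSOTf (cat.), CH2Cl2, −78 → −40 °C, 21 (1.3 equiv); Et3N quench
Reagents that add atoms: none
Why: TMSOTf ionises 21 to the β-face-bridged acetoxonium ion 22, which C8 of unit B, the only free C8 of the trimer, should attack from the α face (cationic flavan-4-yl/arene coupling under neighbouring-group control, 3,4-trans), while the C8 bromine keeps the electrophile from condensing with itself and the chain from growing beyond unit A.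

Step 14
Reactants: 23 protected 8-bromo tetramer A–B–C–D (8-bromo on unit A; 3-O-acetyl on units A and B; 3-OH on unit C; 3-O-benzyl on unit D)
Product: 24 8-bromo-heptadeca-O-benzyl tetramer (3-OH free on units A, B and C)
Conditions: NaOMe (cat.), MeOH/THF, rt
Reagents that add atoms: none
Why: Zemplén transesterification should remove both acetates under basic conditions that leave the benzyl ethers, the aryl bromide, the acid-labile interflavan bonds and all stereocenters untouched.

Step 15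
Reactants: 24 8-bromo-heptadeca-O-benzyl tetramer (3-OH free on units A, B and C)
Product: 25 catechin-(4α→8)-catechin-(4α→8)-catechin-(4α→8)-catechin (CNP0236700.2)
Conditions: H2 (1 atm), Pd(OH)2/C, NaOAc (1.5 equiv), THF/MeOH/H2O, rt
Reagents that add atoms: none
Why: Palladium-catalysed hydrogenolysis should cleave the seventeen benzyl ethers and, by hydrodehalogenation, the C8–Br bond of unit A in one operation, with NaOAc buffering the HBr so that the benzylic interflavan C4–C8 bonds, which need acid to ionise, stay intact.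

Compound list

1 | (+)-catechin, (2R,3S) | Oc1cc(O)c2c(c1)O[C@H](c1ccc(O)c(O)c1)[C@@H](O)C2 | starting material
2 | 5,7,3′,4′-tetra-O-benzyl-(+)-catechin | O(Cc3ccccc3)c1cc(OCc3ccccc3)c2c(c1)O[C@H](c1ccc(OCc3ccccc3)c(OCc3ccccc3)c1)[C@@H](O)C2 | intermediate
3 | (2R,3S,4S)-5,7,3′,4′-tetra-O-benzyl-4-(2-ethoxyethoxy)flavan-3-ol (4β-ether) | O(Cc3ccccc3)c1cc(OCc3ccccc3)c2c(c1)O[C@H](c1ccc(OCc3ccccc3)c(OCc3ccccc3)c1)[C@@H](O)[C@H]2OCCOCC | intermediate
4 | (2R,3S,4S)-3-O-acetyl-5,7,3′,4′-tetra-O-benzyl-4-(2-ethoxyethoxy)flavan (chain-extension electrophile for unit B) | O(Cc3ccccc3)c1cc(OCc3ccccc3)c2c(c1)O[C@H](c1ccc(OCc3ccccc3)c(OCc3ccccc3)c1)[C@@H](OC(C)=O)[C@H]2OCCOCC | intermediate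
5 | 3,5,7,3′,4′-penta-O-benzyl-(+)-catechin | O(Cc3ccccc3)c1cc(OCc3ccccc3)c2c(c1)O[C@H](c1ccc(OCc3ccccc3)c(OCc3ccccc3)c1)[C@@H](OCc3ccccc3)C2 | intermediate
6 | 8-bromo-3,5,7,3′,4′-penta-O-benzyl-(+)-catechin | O(Cc3ccccc3)c1cc(OCc3ccccc3)c2c(c1Br)O[C@H](c1ccc(OCc3ccccc3)c(OCc3ccccc3)c1)[C@@H](OCc3ccccc3)C2 | intermediate
7 | 8-lithio-3,5,7,3′,4′-penta-O-benzyl-(+)-catechin (not isolated) | O(Cc3ccccc3)c1cc(OCc3ccccc3)c2c(c1[Li])O[C@H](c1ccc(OCc3ccccc3)c(OCc3ccccc3)c1)[C@@H](OCc3ccccc3)C2 | intermediate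
8 | 3,5,7,3′,4′-penta-O-benzyl-(+)-catechin-8-carbaldehyde | O(Cc3ccccc3)c1cc(OCc3ccccc3)c2c(c1C=O)O[C@H](c1ccc(OCc3ccccc3)c(OCc3ccccc3)c1)[C@@H](OCc3ccccc3)C2 | intermediate
9 | 3,5-bis(benzyloxy)phenol | Oc1cc(OCc2ccccc2)cc(OCc2ccccc2)c1 | starting material
10 | dibutyl vinylboronate | C=CB(OCCCC)OCCCC | starting material
11 | o-quinone methide: 3,5-bis(benzyloxy)-6-[(penta-O-benzylcatechin-8-yl)methylidene]cyclohexa-2,4-dien-1-one (not isolated; boron-bound in the flask) | O=C1C=C(OCc3ccccc3)C=C(OCc3ccccc3)C1=Cc1c(OCc3ccccc3)cc(OCc3ccccc3)c2c1O[C@H](c1ccc(OCc3ccccc3)c(OCc3ccccc3)c1)[C@@H](OCc3ccccc3)C2 | intermediate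
12 | 3,5-bis(benzyloxy)-2-[(1S)-1-(penta-O-benzylcatechin-8-yl)prop-2-en-1-yl]phenol | C=C[C@@H](c1c(O)cc(OCc3ccccc3)cc1OCc3ccccc3)c1c(OCc3ccccc3)cc(OCc3ccccc3)c2c1O[C@H](c1ccc(OCc3ccccc3)c(OCc3ccccc3)c1)[C@@H](OCc3ccccc3)C2 | intermediate
13 | 3,4-bis(benzyloxy)benzoic acid | OC(=O)c1ccc(OCc2ccccc2)c(OCc2ccccc2)c1 | starting material
14 | 3,5-bis(benzyloxy)-2-[(1S)-1-(penta-O-benzylcatechin-8-yl)prop-2-en-1-yl]phenyl 3,4-bis(benzyloxy)benzoate | C=C[C@@H](c1c(OC(=O)c4ccc(OCc3ccccc3)c(OCc3ccccc3)c4)cc(OCc3ccccc3)cc1OCc3ccccc3)c1c(OCc3ccccc3)cc(OCc3ccccc3)c2c1O[C@H](c1ccc(OCc3ccccc3)c(OCc3ccccc3)c1)[C@@H](OCc3ccccc3)C2 | intermediate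
15 | acyclic enol ether: the 1-[3,4-bis(benzyloxy)phenyl]ethenyl ether of phenol 12 (not isolated) | C=C[C@@H](c1c(OC(=C)c4ccc(OCc3ccccc3)c(OCc3ccccc3)c4)cc(OCc3ccccc3)cc1OCc3ccccc3)c1c(OCc3ccccc3)cc(OCc3ccccc3)c2c1O[C@H](c1ccc(OCc3ccccc3)c(OCc3ccccc3)c1)[C@@H](OCc3ccccc3)C2 | intermediate
16 | (4S)-5,7,3′,4′-tetra-O-benzyl-4-(penta-O-benzylcatechin-8-yl)flav-2-ene (2-aryl-4H-chromene) | c1c(OCc3ccccc3)cc(OCc3ccccc3)c2c1OC(c1ccc(OCc3ccccc3)c(OCc3ccccc3)c1)=C[C@@H]2c1c(OCc3ccccc3)cc(OCc3ccccc3)c2c1O[C@H](c1ccc(OCc3ccccc3)c(OCc3ccccc3)c1)[C@@H](OCc3ccccc3)C2 | intermediate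
17 | C3-alkylborane of unit C (boron on C3, trans to the C4 and C2 aryl groups; not isolated) | c1c(OCc3ccccc3)cc(OCc3ccccc3)c2c1O[C@H](c1ccc(OCc3ccccc3)c(OCc3ccccc3)c1)[C@@H](B)[C@@H]2c1c(OCc3ccccc3)cc(OCc3ccccc3)c2c1O[C@H](c1ccc(OCc3ccccc3)c(OCc3ccccc3)c1)[C@@H](OCc3ccccc3)C2 | intermediate
18 | nona-O-benzyl catechin-(4α→8)-catechin: unit C (2R,3S,4S) with 3-OH free, unit D 3-O-benzyl | c1c(OCc3ccccc3)cc(OCc3ccccc3)c2c1O[C@H](c1ccc(OCc3ccccc3)c(OCc3ccccc3)c1)[C@@H](O)[C@@H]2c1c(OCc3ccccc3)cc(OCc3ccccc3)c2c1O[C@H](c1ccc(OCc3ccccc3)c(OCc3ccccc3)c1)[C@@H](OCc3ccccc3)C2 | intermediate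
19 | acetoxonium triflate from 4: C3–C4 cis-fused 2-methyl-1,3-dioxolan-2-ylium on the β face (not isolated) | O(Cc3ccccc3)c1cc(OCc3ccccc3)c2c(c1)O[C@H](c1ccc(OCc3ccccc3)c(OCc3ccccc3)c1)[C@@H](OC(C)=[O+]4)[C@H]24.[O-]S(=O)(=O)C(F)(F)F | intermediate
20 | protected trimer B–C–D, all 4α→8: unit B 3-O-acetyl tetra-O-benzyl, unit C tetra-O-benzyl with 3-OH, unit D penta-O-benzyl | O(Cc3ccccc3)c1cc(OCc3ccccc3)c2c(c1)O[C@H](c1ccc(OCc3ccccc3)c(OCc3ccccc3)c1)[C@@H](OC(C)=O)[C@@H]2c1c(OCc3ccccc3)cc(OCc3ccccc3)c2c1O[C@H](c1ccc(OCc3ccccc3)c(OCc3ccccc3)c1)[C@@H](O)[C@@H]2c1c(OCc3ccccc3)cc(OCc3ccccc3)c2c1O[C@H](c1ccc(OCc3ccccc3)c(OCc3ccccc3)c1)[C@@H](OCc3ccccc3)C2 | intermediate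
21 | (2R,3S,4S)-3-O-acetyl-5,7,3′,4′-tetra-O-benzyl-8-bromo-4-(2-ethoxyethoxy)flavan (C8-capped electrophile for unit A) | O(Cc3ccccc3)c1cc(OCc3ccccc3)c2c(c1Br)O[C@H](c1ccc(OCc3ccccc3)c(OCc3ccccc3)c1)[C@@H](OC(C)=O)[C@H]2OCCOCC | intermediate
22 | 8-bromo acetoxonium triflate from 21: C3–C4 cis-fused 2-methyl-1,3-dioxolan-2-ylium on the β face (not isolated) | O(Cc3ccccc3)c1cc(OCc3ccccc3)c2c(c1Br)O[C@H](c1ccc(OCc3ccccc3)c(OCc3ccccc3)c1)[C@@H](OC(C)=[O+]4)[C@H]24.[O-]S(=O)(=O)C(F)(F)F | intermediate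
23 | protected 8-bromo tetramer A–B–C–D, all 4α→8: unit A 8-bromo and 3-O-acetyl, unit B 3-O-acetyl, unit C 3-OH, unit D 3-O-benzyl, all phenols benzylated | O(Cc3ccccc3)c1cc(OCc3ccccc3)c2c(c1Br)O[C@H](c1ccc(OCc3ccccc3)c(OCc3ccccc3)c1)[C@@H](OC(C)=O)[C@@H]2c1c(OCc3ccccc3)cc(OCc3ccccc3)c2c1O[C@H](c1ccc(OCc3ccccc3)c(OCc3ccccc3)c1)[C@@H](OC(C)=O)[C@@H]2c1c(OCc3ccccc3)cc(OCc3ccccc3)c2c1O[C@H](c1ccc(OCc3ccccc3)c(OCc3ccccc3)c1)[C@@H](O)[C@@H]2c1c(OCc3ccccc3)cc(OCc3ccccc3)c2c1O[C@H](c1ccc(OCc3ccccc3)c(OCc3ccccc3)c1)[C@@H](OCc3ccccc3)C2 | intermediate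
24 | 8-bromo-heptadeca-O-benzyl tetramer: 8-bromo on unit A, 3-OH free on units A, B and C | O(Cc3ccccc3)c1cc(OCc3ccccc3)c2c(c1Br)O[C@H](c1ccc(OCc3ccccc3)c(OCc3ccccc3)c1)[C@@H](O)[C@@H]2c1c(OCc3ccccc3)cc(OCc3ccccc3)c2c1O[C@H](c1ccc(OCc3ccccc3)c(OCc3ccccc3)c1)[C@@H](O)[C@@H]2c1c(OCc3ccccc3)cc(OCc3ccccc3)c2c1O[C@H](c1ccc(OCc3ccccc3)c(OCc3ccccc3)c1)[C@@H](O)[C@@H]2c1c(OCc3ccccc3)cc(OCc3ccccc3)c2c1O[C@H](c1ccc(OCc3ccccc3)c(OCc3ccccc3)c1)[C@@H](OCc3ccccc3)C2 | intermediate
25 | catechin-(4α→8)-catechin-(4α→8)-catechin-(4α→8)-catechin (CNP0236700.2) | Oc1cc(O)c2c(c1)O[C@H](c1ccc(O)c(O)c1)[C@@H](O)[C@@H]2c1c(O)cc(O)c2c1O[C@H](c1ccc(O)c(O)c1)[C@@H](O)[C@@H]2c1c(O)cc(O)c2c1O[C@H](c1ccc(O)c(O)c1)[C@@H](O)[C@@H]2c1c(O)cc(O)c2c1O[C@H](c1ccc(O)c(O)c1)[C@@H](O)C2 | target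

Total step count: 15.
Longest linear sequence: 12 steps (steps 1, 4, 5, 6, 7, 8, 9, 10, 11, 13, 14, 15); steps 2, 3 and 12 form the branch to electrophiles 4 and 21.

Steps most likely to fail

Step 9. The second stage may stall: the titanium methylidene can decompose before it engages the hindered vinyl group, leaving the acyclic enol ether, or the terminal double bond may migrate into conjugation. The fallback sets out from 14 and separates the two events. Methylenation with Cp2TiMe2 (toluene, 65 °C, dark) gives the enol ether 15, which is isolated on basic alumina. It is then closed by ruthenium-catalysed diene ring-closing metathesis with the second-generation Hoveyda–Grubbs catalyst RuCl2(H2IMes)(=CH–C6H4-2-O-i-Pr) (toluene, 80 °C, argon sparge to remove ethylene). The route is rejoined at 16; this fallback makes no compound outside the compound list (F0).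

Step 7. The ortho-hydroxyalkylation of the phenol by the hindered, electron-rich aldehyde may be sluggish, and facial discrimination at the o-quinone methide (its methide carbon lies between two 2,6-dioxygenated aryl groups) may be poor. The fallback sets out from 8 and 9 and drops catalyst control. Acid-mediated three-component condensation with TolSO2Na (aqueous HCO2H, rt) should give the o-hydroxybenzyl sulfone 3,5-bis(benzyloxy)-2-[(penta-O-benzylcatechin-8-yl)(p-tolylsulfonyl)methyl]phenol F1. Excess CH2=CHMgBr (THF, −78 → 0 °C) then deprotonates the phenol, expels sulfinate to the o-quinone methide 11 and adds vinyl in a 1,4-manner. Because unit D is enantiopure, the two products are diastereomers: 12 and its (1R)-diarylmethine epimer F2. They are separated by chromatography and the route is rejoined at 12.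

Step 10. Facial selectivity of the borane may be incomplete, or the β-aryloxy borane may eliminate with opening of the pyran ring. The fallback sets out from 16. Epoxidation with dimethyldioxirane (acetone/CH2Cl2, −40 °C) on the face opposite the C4 aryl group should give the 2β,3β-epoxide F3. Reductive opening with i-Bu2AlH (CH2Cl2, −78 °C) follows: aluminium binds the epoxide oxygen, the C2–O bond ionises to the O1-stabilised benzylic cation and hydride is delivered from the aluminate on the same face. Hydrogen at C2 thus ends cis to the C3 oxygen (2,3-trans), and the route is rejoined at 18.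

Further compounds
F1 | step 7 | 3,5-bis(benzyloxy)-2-[(penta-O-benzylcatechin-8-yl)(p-tolylsulfonyl)methyl]phenol (mixture at the sulfonyl carbon) | Cc1ccc(cc1)S(=O)(=O)C(c1c(O)cc(OCc3ccccc3)cc1OCc3ccccc3)c1c(OCc3ccccc3)cc(OCc3ccccc3)c2c1O[C@H](c1ccc(OCc3ccccc3)c(OCc3ccccc3)c1)[C@@H](OCc3ccccc3)C2
F2 | step 7 | 3,5-bis(benzyloxy)-2-[(1R)-1-(penta-O-benzylcatechin-8-yl)prop-2-en-1-yl]phenol (diarylmethine epimer of 12) | C=C[C@H](c1c(O)cc(OCc3ccccc3)cc1OCc3ccccc3)c1c(OCc3ccccc3)cc(OCc3ccccc3)c2c1O[C@H](c1ccc(OCc3ccccc3)c(OCc3ccccc3)c1)[C@@H](OCc3ccccc3)C2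
F0 | step 9 | none | none
F3 | step 10 | 2β,3β-epoxide of flav-2-ene 16 (oxirane on the face opposite the C4 aryl group) | c1c(OCc3ccccc3)cc(OCc3ccccc3)c2c1O[C@@]5(c1ccc(OCc3ccccc3)c(OCc3ccccc3)c1)O[C@H]5[C@@H]2c1c(OCc3ccccc3)cc(OCc3ccccc3)c2c1O[C@H](c1ccc(OCc3ccccc3)c(OCc3ccccc3)c1)[C@@H](OCc3ccccc3)C2
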